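The route rests on disconnecting the C1'–C2' bond of the side chain carried by C4 of the furan ring (O1, C2 aryl, C3–H, C4, C5–H). The unit O–C1'–C2'–C3'=C4'(CH3)2 is a homoallylic carbinol with a gem-dimethyl alkene terminus, which a [2,3]-Wittig shift of a furylmethyl 1,1-dimethylallyl ether exploits. In one operation, under a chiral bis(oxazoline)-bound alkyllithium, the C1'–C2' bond is made, the R centre at C1' is set and the linear prenyl chain appears, with no ring closed. The precursor is an achiral 2-aryl-4-(alkoxymethyl)furan whose hydroquinone is masked as two triisopropylsilyl ethers, sturdier than tert-butyldimethylsilyl toward alkoxide and alkyllithium.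

Key step: step 7

Remark: the (S,S)-bis(oxazoline) is assumed to be the antipode that gives the R carbinol; if a trial run shows the opposite sense, the (R,R)-ligand from D-valinol is used in the same way.

Step 1
Reactants: 1 bromohydroquinone (2-bromobenzene-1,4-diol)
Product: 2 2-bromo-1,4-bis(triisopropylsilyloxy)benzene
Conditions: TIPSCl (2.5 equiv), imidazole, DMF, rt to 40 °C
Reagents that add atoms: triisopropylsilyl chloride, CC(C)[Si](Cl)(C(C)C)C(C)C
Why: Silyl ether formation by imidazole-promoted O-silylation of both phenols, the hindered hydroxyl next to bromine included at slightly raised temperature, gives a bis-silyl ether that should withstand the later alkoxide and t-BuLi steps; no stereocentre is involved.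

Step 2
Reactants: 2 2-bromo-1,4-bis(triisopropylsilyloxy)benzene
Product: 3 2-[2,5-bis(triisopropylsilyloxy)phenyl]-4,4,5,5-tetramethyl-1,3,2-dioxaborolane
Conditions: B2pin2, Pd(dppf)Cl2 (3 mol %), KOAc, 1,4-dioxane, 90 °C
Reagents that add atoms: bis(pinacolato)diboron, CC1(C)OB(OC1(C)C)B1OC(C)(C)C(C)(C)O1
Why: Miyaura borylation (oxidative addition of the aryl bromide to zerovalent palladium, acetate-assisted transmetalation with B2pin2, reductive elimination) should give the arylboronate, KOAc being too weak a base to cleave the aryl silyl ethers.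

Step 3
Reactants: 3 2-[2,5-bis(triisopropylsilyloxy)phenyl]-4,4,5,5-tetramethyl-1,3,2-dioxaborolane and 4 methyl 5-bromofuran-3-carboxylate
Product: 5 methyl 5-[2,5-bis(triisopropylsilyloxy)phenyl]furan-3-carboxylate
Conditions: Pd(OAc)2 (2 mol %), SPhos (2-dicyclohexylphosphino-2',6'-dimethoxybiphenyl, 4 mol %), K3PO4, toluene/H2O (10:1), 80 °C
Reagents that add atoms: none
Why: Suzuki–Miyaura coupling, in which the electron-poor 2-bromofuran adds readily to zerovalent palladium and the bulky electron-rich phosphine carries the ortho-silyloxy arylboronate through transmetalation, fixes the aryl group unambiguously on the furan carbon that becomes C2.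

Step 4
Reactants: 5 methyl 5-[2,5-bis(triisopropylsilyloxy)phenyl]furan-3-carboxylate
Product: 6 {5-[2,5-bis(triisopropylsilyloxy)phenyl]furan-3-yl}methanol
Conditions: i-Bu2AlH (2.5 equiv), CH2Cl2, −78 to 0 °C; aq potassium sodium tartrate
Reagents that add atoms: none
Why: Hydride reduction of the ester to the primary alcohol with i-Bu2AlH, to which the furan and the aryl silyl ethers are inert.

Step 5
Reactants: 6 {5-[2,5-bis(triisopropylsilyloxy)phenyl]furan-3-yl}methanol
Product: 8 2-[2,5-bis(triisopropylsilyloxy)phenyl]-4-(chloromethyl)furan, via furylmethyl methanesulfonate 7 (not isolated)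
Conditions: MsCl, Et3N, CH2Cl2, 0 °C; then LiCl, DMF, 0 °C to rt
Reagents that add atoms: methanesulfonyl chloride, CS(=O)(=O)Cl (atoms kept in intermediate 7 only); lithium chloride, [Li+].[Cl-] (chlorine of 8)
Why: O-Sulfonylation followed by SN2 displacement of the primary furylmethyl mesylate by chloride should give the chloride without free acid, so neither the furan nor the silyl ethers meet HCl.

Step 6
Reactants: 8 2-[2,5-bis(triisopropylsilyloxy)phenyl]-4-(chloromethyl)furan and 9 2-methylbut-3-en-2-ol
Product: 11 2-[2,5-bis(triisopropylsilyloxy)phenyl]-4-{[(2-methylbut-3-en-2-yl)oxy]methyl}furan, via sodium 2-methylbut-3-en-2-olate 10 (not isolated)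
Conditions: 9, NaH, THF, 0 °C to rt; then 8, n-Bu4NI (cat.), DMF, 0 °C to rt
Reagents that add atoms: sodium hydride, [Na+].[H-] (sodium in intermediate 10 only)
Why: Williamson ether synthesis, in which the tertiary alkoxide displaces the primary furylmethyl chloride under iodide catalysis; elimination is impossible for want of a beta hydrogen, and the triisopropylsilyl groups are too hindered for silyl transfer to the alkoxide.

Step 7
Reactants: 11 2-[2,5-bis(triisopropylsilyloxy)phenyl]-4-{[(2-methylbut-3-en-2-yl)oxy]methyl}furan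
Product: 13 (R)-1-{5-[2,5-bis(triisopropylsilyloxy)phenyl]furan-3-yl}-4-methylpent-3-en-1-ol, via alpha-lithio ether 12 (not isolated)
Conditions: t-BuLi and (S,S)-2,2'-(pentane-3,3-diyl)bis(4-isopropyl-4,5-dihydrooxazole) (1.5 equiv each, premixed), hexane, −78 °C; then aq NH4Cl
Reagents that add atoms: tert-butyllithium, [Li]C(C)(C)C (lithium in intermediate 12 only)
Why: The ligand-bound t-BuLi removes a proton from the furylic OCH2 carbon of 11, and the alpha-oxy carbanion 12 attacks the terminal CH2 of the vinyl group through a five-membered envelope transition state while the O–C(CH3)2 bond breaks, so the C1'–C2' bond forms suprafacially and the lithium alkoxide of 13 results. The closest known reaction type is the enantioselective [2,3]-Wittig rearrangement of benzylic allyl ethers mediated by an alkyllithium and a chiral bis(oxazoline), applied here to a heteroarylmethyl tertiary-allyl ether. No ring is closed. The C1' stereocentre is controlled by the reagent alone: the C2-symmetric bis(oxazoline) on lithium differentiates the two faces of the carbanion carbon, by selective proton removal or by equilibration of the diastereomeric ligand-bound carbanions, before the concerted shift. The step needs lateral rather than ring lithiation and a [2,3] rather than a [1,2] shift: the ether oxygen guides the base to the adjacent furylic CH2, the aryl group blocks C2 of the furan so that C5–H is the only competing ring site, the triisopropylsilyl ethers resist attack at silicon and ortho-lithiation, and hexane at −78 °C disfavours the radical [1,2] pathway. The 1,1-dimethylallyl group delivers the linear prenyl chain with no alkene geometry to set.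

Step 8
Reactants: 13 (R)-1-{5-[2,5-bis(triisopropylsilyloxy)phenyl]furan-3-yl}-4-methylpent-3-en-1-ol and 14 3-methylbutanoyl chloride
Product: 15 (R)-1-{5-[2,5-bis(triisopropylsilyloxy)phenyl]furan-3-yl}-4-methylpent-3-en-1-yl 3-methylbutanoate
Conditions: pyridine, 4-(dimethylamino)pyridine (cat.), CH2Cl2, 0 °C
Reagents that add atoms: none
Why: Nucleophile-catalysed O-acylation esterifies the secondary alcohol without touching the C1'–O bond, so the R configuration is retained, and the basic medium prevents ionisation of the furylic carbinol.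

Step 9
Reactants: 15 (R)-1-{5-[2,5-bis(triisopropylsilyloxy)phenyl]furan-3-yl}-4-methylpent-3-en-1-yl 3-methylbutanoate
Product: 16 (R)-1-[5-(2,5-dihydroxyphenyl)furan-3-yl]-4-methylpent-3-en-1-yl 3-methylbutanoate
Conditions: n-Bu4NF, AcOH (1:1, 2.5 equiv), THF, 0 °C, argon
Reagents that add atoms: none
Why: Fluoride-induced desilylation of the two aryl silyl ethers, buffered with acetic acid so that the phenoxides are protonated at once and neither attack the ester nor oxidise in an uncontrolled way; the ester and the C1' centre are not affected.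

Step 10
Reactants: 16 (R)-1-[5-(2,5-dihydroxyphenyl)furan-3-yl]-4-methylpent-3-en-1-yl 3-methylbutanoate
Product: 17 (R)-1-[5-(3,6-dioxocyclohexa-1,4-dien-1-yl)furan-3-yl]-4-methylpent-3-en-1-yl 3-methylbutanoate (CNP0219765.1)
Conditions: Ag2O, MgSO4, Et2O, rt, dark
Reagents that add atoms: none
Why: Two-electron oxidation of the hydroquinone to the 1,4-benzoquinone by Ag2O under neutral anhydrous conditions should leave the furan, the trisubstituted alkene, the ester and the C1' stereocentre untouched.

Compound list

1 | bromohydroquinone (2-bromobenzene-1,4-diol) | Oc1ccc(O)c(Br)c1 | starting material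
2 | 2-bromo-1,4-bis(triisopropylsilyloxy)benzene | Brc1cc(O[Si](C(C)C)(C(C)C)C(C)C)ccc1O[Si](C(C)C)(C(C)C)C(C)C | intermediate
3 | 2-[2,5-bis(triisopropylsilyloxy)phenyl]-4,4,5,5-tetramethyl-1,3,2-dioxaborolane | CC1(C)OB(OC1(C)C)c1cc(O[Si](C(C)C)(C(C)C)C(C)C)ccc1O[Si](C(C)C)(C(C)C)C(C)C | intermediate
4 | methyl 5-bromofuran-3-carboxylate | COC(=O)c1coc(Br)c1 | starting material
5 | methyl 5-[2,5-bis(triisopropylsilyloxy)phenyl]furan-3-carboxylate | COC(=O)c1coc(-c2cc(O[Si](C(C)C)(C(C)C)C(C)C)ccc2O[Si](C(C)C)(C(C)C)C(C)C)c1 | intermediate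
6 | {5-[2,5-bis(triisopropylsilyloxy)phenyl]furan-3-yl}methanol | OCc1coc(-c2cc(O[Si](C(C)C)(C(C)C)C(C)C)ccc2O[Si](C(C)C)(C(C)C)C(C)C)c1 | intermediate
7 | {5-[2,5-bis(triisopropylsilyloxy)phenyl]furan-3-yl}methyl methanesulfonate | CS(=O)(=O)OCc1coc(-c2cc(O[Si](C(C)C)(C(C)C)C(C)C)ccc2O[Si](C(C)C)(C(C)C)C(C)C)c1 | intermediate
8 | 2-[2,5-bis(triisopropylsilyloxy)phenyl]-4-(chloromethyl)furan | ClCc1coc(-c2cc(O[Si](C(C)C)(C(C)C)C(C)C)ccc2O[Si](C(C)C)(C(C)C)C(C)C)c1 | intermediate
9 | 2-methylbut-3-en-2-ol | CC(C)(O)C=C | starting material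
10 | sodium 2-methylbut-3-en-2-olate | [Na+].[O-]C(C)(C)C=C | intermediate
11 | 2-[2,5-bis(triisopropylsilyloxy)phenyl]-4-{[(2-methylbut-3-en-2-yl)oxy]methyl}furan | C=CC(C)(C)OCc1coc(-c2cc(O[Si](C(C)C)(C(C)C)C(C)C)ccc2O[Si](C(C)C)(C(C)C)C(C)C)c1 | intermediate
12 | alpha-lithio derivative of 11, lithiated at the furylic OCH carbon (ligand-bound, configurationally labile) | [Li]C(OC(C)(C)C=C)c1coc(-c2cc(O[Si](C(C)C)(C(C)C)C(C)C)ccc2O[Si](C(C)C)(C(C)C)C(C)C)c1 | intermediate
13 | (R)-1-{5-[2,5-bis(triisopropylsilyloxy)phenyl]furan-3-yl}-4-methylpent-3-en-1-ol | CC(C)=CC[C@@H](O)c1coc(-c2cc(O[Si](C(C)C)(C(C)C)C(C)C)ccc2O[Si](C(C)C)(C(C)C)C(C)C)c1 | intermediate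
14 | 3-methylbutanoyl chloride | CC(C)CC(Cl)=O | starting material
15 | (R)-1-{5-[2,5-bis(triisopropylsilyloxy)phenyl]furan-3-yl}-4-methylpent-3-en-1-yl 3-methylbutanoate | CC(C)=CC[C@@H](OC(=O)CC(C)C)c1coc(-c2cc(O[Si](C(C)C)(C(C)C)C(C)C)ccc2O[Si](C(C)C)(C(C)C)C(C)C)c1 | intermediate
16 | (R)-1-[5-(2,5-dihydroxyphenyl)furan-3-yl]-4-methylpent-3-en-1-yl 3-methylbutanoate | CC(C)=CC[C@@H](OC(=O)CC(C)C)c1coc(-c2cc(O)ccc2O)c1 | intermediate
17 | (R)-1-[5-(3,6-dioxocyclohexa-1,4-dien-1-yl)furan-3-yl]-4-methylpent-3-en-1-yl 3-methylbutanoate | CC(C)=CC[C@@H](OC(=O)CC(C)C)c1coc(C2=CC(=O)C=CC2=O)c1 | target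

Total step count: 10. Longest linear sequence: 10 steps (1 to 17).

Steps most likely to fail

Step 7. The ligand-bound base may discriminate poorly between the two faces of the carbanion carbon, may lithiate ring C5–H instead of the OCH2 group, or the carbanion may leak into the [1,2] shift. The fallback sets out from alcohol 6 and comes back at 13. Oxidation of 6 with MnO2 (CH2Cl2, rt) should give 5-[2,5-bis(triisopropylsilyloxy)phenyl]furan-3-carbaldehyde F1. Asymmetric allylboration of F1 follows with (+)-B-allyldiisopinocampheylborane, the reagent antipode derived from (−)-alpha-pinene and expected to give R aryl carbinols (made from (+)-Ipc2BOMe and allylmagnesium bromide; Et2O, −78 °C; NaBO3·4H2O work-up). This should give (R)-1-{5-[2,5-bis(triisopropylsilyloxy)phenyl]furan-3-yl}but-3-en-1-ol F2. Cross-metathesis of F2 with 2-methylbut-2-ene (second-generation Grubbs catalyst, CH2Cl2, rt to 40 °C) then installs the gem-dimethyl terminus and gives 13.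

Step 6. Substitution by the hindered tertiary alkoxide may be slow enough for silyl transfer from an aryl oxygen to the alkoxide, or for decay of the furylmethyl chloride, to take over. The fallback moves the etherification onto a silyl-free fragment; it sets out from bromofuroate 4 and comes back at 11. Reduction of 4 with i-Bu2AlH (CH2Cl2, −78 °C) should give (5-bromofuran-3-yl)methanol F3. Appel bromination (CBr4, PPh3, CH2Cl2, 0 °C) then gives 2-bromo-4-(bromomethyl)furan F4. Williamson etherification of F4 with alkoxide 10 (THF, 0 °C to rt) gives 2-bromo-4-{[(2-methylbut-3-en-2-yl)oxy]methyl}furan F5. Suzuki–Miyaura coupling of F5 with boronate 3 (Pd(OAc)2, SPhos, K3PO4, toluene/H2O, 60 °C) gives 11.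

Step 3. Protodeboronation of the hindered ortho-silyloxy arylboronate may outrun transmetalation, or the ester may hydrolyse under the aqueous base. The fallback reverses the roles of the partners; it sets out from bromide 2 and comes back at 5. Sterically controlled C–H borylation of methyl furan-3-carboxylate F6 at C5 ([Ir(OMe)(cod)]2, 4,4'-di-tert-butyl-2,2'-bipyridine, B2pin2, hexane, rt to 50 °C) should give methyl 5-(4,4,5,5-tetramethyl-1,3,2-dioxaborolan-2-yl)furan-3-carboxylate F7. Suzuki–Miyaura coupling of F7 with 2 (Pd(OAc)2, XPhos (2-dicyclohexylphosphino-2',4',6'-triisopropylbiphenyl), K3PO4, THF/H2O, 40 °C) gives 5.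

Further compounds

F1 | step 7 | 5-[2,5-bis(triisopropylsilyloxy)phenyl]furan-3-carbaldehyde | O=Cc1coc(-c2cc(O[Si](C(C)C)(C(C)C)C(C)C)ccc2O[Si](C(C)C)(C(C)C)C(C)C)c1
F2 | step 7 | (R)-1-{5-[2,5-bis(triisopropylsilyloxy)phenyl]furan-3-yl}but-3-en-1-ol | C=CC[C@@H](O)c1coc(-c2cc(O[Si](C(C)C)(C(C)C)C(C)C)ccc2O[Si](C(C)C)(C(C)C)C(C)C)c1
F3 | step 6 | (5-bromofuran-3-yl)methanol | OCc1coc(Br)c1
F4 | step 6 | 2-bromo-4-(bromomethyl)furan | BrCc1coc(Br)c1
F5 | step 6 | 2-bromo-4-{[(2-methylbut-3-en-2-yl)oxy]methyl}furan | C=CC(C)(C)OCc1coc(Br)c1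
F6 | step 3 | methyl furan-3-carboxylate | COC(=O)c1ccoc1
F7 | step 3 | methyl 5-(4,4,5,5-tetramethyl-1,3,2-dioxaborolan-2-yl)furan-3-carboxylate | COC(=O)c1coc(B2OC(C)(C)C(C)(C)O2)c1
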